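**Plan**
- Retrosynthetic cuts: epoxide C6'–O (from a hydroxy mesylate), C5'–C6' (acylation of an alkylmetal made from a vinyl group), then ring D at C11–C1' and O–C3' together (formal 3+3 annulation), prenyl–aryl (Stille), C11–aryl (enolate arylation), diaryl ether (SNAr).
- Enabling feature: ring D is the cyclic enol ether of the C10 ketone of a dibenz[b,f]oxepin-10(11H)-one. C11 (benzylic and α to C=O) and the oxygen on C10 are a 1,3-C,O-bis-nucleophile that takes up a C3 bis-electrophile (alkyl bromide at C1', π-allyl terminus at C3').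
- Forward order: ring A + ring B → diaryl ether → oxepinone ring C → prenyl on ring A → ring D (one-pot C-alkylation/asymmetric allylic O-alkylation) → side chain from the vinyl group → epoxide closure and desilylation.
- Stereochemistry: C3' (S) from the chiral diphosphine ligand in the allylic etherification; C6' (S) from a CBS reduction to the (R)-carbinol, then inversion on epoxide closure.
- Locants: dibenz[b,f]oxepine numbering for the core (ring A = C1–C4, ring B = C6–C9); side chain C1' (CH2 on C11) to C7' (CMe2); C3' is the quaternary carbon; ring D is the dihydropyran.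

Key step: step 10

Assumption: the (S,S)-ligand is taken to give (S) at C3' from the (E)-carbonate, by analogy with the known phenol cyclisations; if the sense is the opposite one, the (R,R)-ligand is used and nothing else changes.

Step 1
Reactants: 1 4-bromo-3-methoxyphenol
Product: 2 4-bromo-2-iodo-5-methoxyphenol
Conditions: N-iodosuccinimide, TsOH (cat.), MeCN, 0 °C to rt
Reagents that add atoms: N-iodosuccinimide, O=C1CCC(=O)N1I
Why: Electrophilic aromatic iodination; the hydroxyl directs ortho, the site between OH and OMe is hindered, so iodine should enter the position ortho to OH and para to OMe.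

Step 2
Reactants: 2 4-bromo-2-iodo-5-methoxyphenol; 3 1-(2-fluoro-4-methoxyphenyl)ethanone
Product: 4 1-[2-(4-bromo-2-iodo-5-methoxyphenoxy)-4-methoxyphenyl]ethanone
Conditions: Cs2CO3, DMSO, 100 °C
Reagents that add atoms: none
Why: Nucleophilic aromatic substitution (SNAr); the ortho-acetyl group activates the C–F bond of 3 towards the phenoxide of 2, while the unactivated aryl iodide and bromide stay untouched.

Step 3
Reactants: 4 diaryl ether methyl ketone
Product: 5 2-bromo-3,7-dimethoxydibenz[b,f]oxepin-10(11H)-one
Conditions: Pd2(dba)3 (cat.), Xantphos (cat.), NaOtBu, toluene, 60 °C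
Reagents that add atoms: none
Why: Pd-catalysed intramolecular α-arylation of the methyl ketone enolate closes the seven-membered ring C; oxidative addition should prefer C–I over C–Br at this temperature and only the iodide is placed to cyclise.

Step 4
Reactants: 5 2-bromo-3,7-dimethoxydibenz[b,f]oxepin-10(11H)-one
Product: 6 2-bromo-3,7-dihydroxydibenz[b,f]oxepin-10(11H)-one
Conditions: BBr3, CH2Cl2, −78 °C to rt; then H2O
Reagents that add atoms: none
Why: Lewis acid cleavage of both aryl methyl ethers; diaryl ether, ketone and aryl bromide are inert to BBr3, and the step is placed before any acid-sensitive alkene is present.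

Step 5
Reactants: 6 2-bromo-3,7-dihydroxydibenz[b,f]oxepin-10(11H)-one
Product: 7 2-bromo-3,7-bis(tert-butyldimethylsilyloxy)dibenz[b,f]oxepin-10(11H)-one
Conditions: TBSCl, imidazole, DMF, rt
Reagents that add atoms: tert-butyldimethylsilyl chloride, CC(C)(C)[Si](C)(C)Cl
Why: Silylation of both phenols gives ethers that tolerate amide bases, tin and zirconium reagents and are removed at the end by carbonate in methanol.

Step 6
Reactants: 7 bis-silyl bromo ketone; 8 tributyl(3-methylbut-2-en-1-yl)stannane
Product: 9 3,7-bis(tert-butyldimethylsilyloxy)-2-(3-methylbut-2-en-1-yl)dibenz[b,f]oxepin-10(11H)-one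
Conditions: Pd(PPh3)4 (cat.), DMF, 90 °C
Reagents that add atoms: none
Why: Stille coupling of the aryl bromide with the prenylstannane; coupling at the less hindered allyl terminus should give the linear prenyl arene, and the neutral conditions spare the enolisable ketone and the silyl ethers.

Step 7
Reactants: 10 tert-butyl(but-3-yn-1-yloxy)dimethylsilane
Product: 12 (E)-5-(tert-butyldimethylsilyloxy)-3-methylpent-2-en-1-ol, via (E)-alkenyldimethylalane 11 (not isolated)
Conditions: AlMe3, Cp2ZrCl2 (cat.), CH2Cl2, 0 °C to rt; then n-BuLi, (CH2O)n, THF, −78 °C to rt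
Reagents that add atoms: trimethylaluminium, C[Al](C)C; formaldehyde (from paraformaldehyde), C=O
Why: Negishi zirconium-catalysed carboalumination adds Me and Al syn across the terminal alkyne, which fixes the (E)-trisubstituted alkene; the alanate then adds to formaldehyde with retention.

Step 8
Reactants: 12 (E)-allylic alcohol
Product: 13 (E)-5-(tert-butyldimethylsilyloxy)-3-methylpent-2-en-1-yl methyl carbonate
Conditions: ClCO2Me, pyridine, CH2Cl2, 0 °C
Reagents that add atoms: methyl chloroformate, COC(=O)Cl
Why: Acylation of the only free hydroxyl installs the leaving group for the later π-allyl formation.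

Step 9
Reactants: 13 (E)-silyloxy allyl carbonate
Product: 14 (E)-5-bromo-3-methylpent-2-en-1-yl methyl carbonate
Conditions: Ph3PBr2, CH2Cl2, 0 °C to rt
Reagents that add atoms: dibromotriphenylphosphorane, BrP(Br)(c1ccccc1)(c1ccccc1)c1ccccc1
Why: Appel-type substitution of the primary silyl ether (oxyphosphonium, then SN2 by bromide) gives the bromide directly; the methyl carbonate is not ionised without a metal catalyst.

Step 10
Reactants: 9 bis-silyl prenyl ketone; 14 (E)-bromo allyl carbonate
Product: 16 (S)-C3'-methyl-C3'-vinyl dihydropyran-fused bis-silyl ether, via C11-alkylated allyl carbonate 15 (not isolated)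
Conditions: KHMDS, NaI (cat.), THF–DMPU, −78 to 0 °C; then Pd2(dba)3·CHCl3 (cat.), (S,S)-N,N'-(cyclohexane-1,2-diyl)bis[2-(diphenylphosphino)benzamide] (cat.), THF, rt
Reagents that add atoms: none
Why: Proposed new method: one-pot formal (3+3) annulation in which the potassium enolate of 9 is first C-alkylated at C11 by the primary bromide of 14 (SN2, forms C11–C1'), and ketone 15 is then ionised at its allylic carbonate by zerovalent palladium to a π-allyl complex whose substituted terminus C3' is attacked by the enolate oxygen (forms O–C3') with loss of CO2 and methanol. The closest known reaction types are the Pd-catalysed asymmetric allylic etherification of phenols onto (E)-trisubstituted allyl carbonates (2-methyl-2-vinylchromans) and the Pd-catalysed O-cyclisation of β-dicarbonyl enolates to vinyl-dihydrofurans; an α-aryl ketone enolate as oxygen nucleophile for a tetrasubstituted centre is the new element. Ring D closes in a 6-exo mode onto the allyl terminus; C-attack would need a four-membered ring or, at C5', a six-membered ring holding an (E)-alkene, so ring size should enforce O-alkylation at C3'. The stereocentre C3' is set by the chiral pocket of the diphosphine, which should select one face of the allyl complex that equilibrates through its CH2 terminus before the cyclisation. The step needs C- over O-alkylation in the first stage (soft primary halide, potassium enolate) and survival of the aryl silyl ethers and the prenyl group, which are inert to KHMDS at low temperature and to π-allyl chemistry.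

Step 11
Reactants: 16 (S)-vinyl dihydropyran; 17 2-acetoxy-2-methylpropanoyl chloride
Product: 19 side-chain α-acetoxy ketone, via alkylzirconocene chloride 18 (not isolated)
Conditions: Cp2Zr(H)Cl, THF, rt; then 17, CuBr·SMe2 (cat.), 0 °C to rt
Reagents that add atoms: none
Why: Hydrozirconation puts Zr on the terminal carbon C5' of the monosubstituted vinyl group (the trisubstituted prenyl alkene and the tetrasubstituted enol ether react far more slowly), and copper-catalysed acylation of the alkylzirconocene gives the C6' ketone.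

Step 12
Reactants: 19 side-chain α-acetoxy ketone
Product: 20 (R)-C6' carbinol
Conditions: (S)-Me-CBS oxazaborolidine (cat.), catecholborane, toluene, −40 °C
Reagents that add atoms: none
Why: Corey–Bakshi–Shibata reduction; the catalyst distinguishes the bulky C(OAc)Me2 group from the primary chain and the (S)-catalyst should give the (R)-carbinol, while catecholborane does not hydroborate the alkenes at this temperature.

Step 13
Reactants: 20 (R)-C6' carbinol
Product: 21 (R)-C6' mesylate
Conditions: MsCl, Et3N, CH2Cl2, −10 °C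
Reagents that add atoms: methanesulfonyl chloride, CS(=O)(=O)Cl
Why: Sulfonylation of the only free hydroxyl, with retention at C6', done cold and quickly so that the tertiary acetate does not migrate.

Step 14
Reactants: 21 (R)-C6' mesylate
Product: 22 CNP0299249.1 (target)
Conditions: K2CO3, MeOH, rt to 40 °C
Reagents that add atoms: none
Why: Methanolysis of the tertiary acetate frees an alkoxide that displaces the neighbouring mesylate (intramolecular SN2, inversion to the (S)-epoxide), and the same conditions cleave both aryl silyl ethers; epoxide, enol ether and prenyl group are stable to carbonate in methanol.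

**Compound list**
1 | 4-bromo-3-methoxyphenol | COc1cc(O)ccc1Br | starting material
2 | 4-bromo-2-iodo-5-methoxyphenol | COc1cc(O)c(I)cc1Br | intermediate
3 | 1-(2-fluoro-4-methoxyphenyl)ethanone | CC(=O)c1ccc(OC)cc1F | starting material
4 | 1-[2-(4-bromo-2-iodo-5-methoxyphenoxy)-4-methoxyphenyl]ethanone | CC(=O)c1ccc(OC)cc1Oc1cc(OC)c(Br)cc1I | intermediate
5 | 2-bromo-3,7-dimethoxydibenz[b,f]oxepin-10(11H)-one | O=C1Cc2cc(Br)c(OC)cc2Oc2cc(OC)ccc21 | intermediate
6 | 2-bromo-3,7-dihydroxydibenz[b,f]oxepin-10(11H)-one | O=C1Cc2cc(Br)c(O)cc2Oc2cc(O)ccc21 | intermediate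
7 | 2-bromo-3,7-bis(tert-butyldimethylsilyloxy)dibenz[b,f]oxepin-10(11H)-one | O=C1Cc2cc(Br)c(O[Si](C)(C)C(C)(C)C)cc2Oc2cc(O[Si](C)(C)C(C)(C)C)ccc21 | intermediate
8 | tributyl(3-methylbut-2-en-1-yl)stannane | CCCC[Sn](CCCC)(CCCC)CC=C(C)C | starting material
9 | 3,7-bis(tert-butyldimethylsilyloxy)-2-(3-methylbut-2-en-1-yl)dibenz[b,f]oxepin-10(11H)-one | O=C1Cc2cc(CC=C(C)C)c(O[Si](C)(C)C(C)(C)C)cc2Oc2cc(O[Si](C)(C)C(C)(C)C)ccc21 | intermediate
10 | tert-butyl(but-3-yn-1-yloxy)dimethylsilane | C#CCCO[Si](C)(C)C(C)(C)C | starting material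
11 | (E)-[4-(tert-butyldimethylsilyloxy)-2-methylbut-1-en-1-yl]dimethylalane | C/C(CCO[Si](C)(C)C(C)(C)C)=C\[Al](C)C | intermediate (not isolated)
12 | (E)-5-(tert-butyldimethylsilyloxy)-3-methylpent-2-en-1-ol | C/C(CCO[Si](C)(C)C(C)(C)C)=C\CO | intermediate
13 | (E)-5-(tert-butyldimethylsilyloxy)-3-methylpent-2-en-1-yl methyl carbonate | C/C(CCO[Si](C)(C)C(C)(C)C)=C\COC(=O)OC | intermediate
14 | (E)-5-bromo-3-methylpent-2-en-1-yl methyl carbonate | C/C(CCBr)=C\COC(=O)OC | intermediate
15 | 3,7-bis(tert-butyldimethylsilyloxy)-11-[(E)-5-(methoxycarbonyloxy)-3-methylpent-3-en-1-yl]-2-(3-methylbut-2-en-1-yl)dibenz[b,f]oxepin-10(11H)-one (C11 racemic) | O=C1C(CC/C(C)=C/COC(=O)OC)c2cc(CC=C(C)C)c(O[Si](C)(C)C(C)(C)C)cc2Oc2cc(O[Si](C)(C)C(C)(C)C)ccc21 | intermediate (not isolated)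
16 | 3,7-bis-TBS ether of the 2-prenyl dibenz[b,f]oxepine whose C10=C11 bond is fused to a 3,4-dihydro-2H-pyran (ring O on C10, CH2 on C11); C3' carries methyl and vinyl, (S) | CC(C)=CCc1cc2c(cc1O[Si](C)(C)C(C)(C)C)Oc1cc(O[Si](C)(C)C(C)(C)C)ccc1C1=C2CC[C@@](C)(C=C)O1 | intermediate
17 | 2-acetoxy-2-methylpropanoyl chloride | CC(=O)OC(C)(C)C(=O)Cl | starting material
18 | chlorobis(cyclopentadienyl)zirconium alkyl from 16 (Zr on C5'), (S) at C3' | CC(C)=CCc1cc2c(cc1O[Si](C)(C)C(C)(C)C)Oc1cc(O[Si](C)(C)C(C)(C)C)ccc1C1=C2CC[C@@](C)(CC[Zr](Cl)(C2C=CC=C2)C2C=CC=C2)O1 | intermediate (not isolated)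
19 | as 16 with C3' carrying methyl and a 4-acetoxy-4-methyl-3-oxopentyl chain, (S) at C3' | CC(C)=CCc1cc2c(cc1O[Si](C)(C)C(C)(C)C)Oc1cc(O[Si](C)(C)C(C)(C)C)ccc1C1=C2CC[C@@](C)(CCC(=O)C(C)(C)OC(C)=O)O1 | intermediate
20 | as 19 with the ketone reduced to the (R)-C6' carbinol; (3'S,6'R) | CC(C)=CCc1cc2c(cc1O[Si](C)(C)C(C)(C)C)Oc1cc(O[Si](C)(C)C(C)(C)C)ccc1C1=C2CC[C@@](C)(CC[C@@H](O)C(C)(C)OC(C)=O)O1 | intermediate
21 | methanesulfonate of 20; (3'S,6'R) | CC(C)=CCc1cc2c(cc1O[Si](C)(C)C(C)(C)C)Oc1cc(O[Si](C)(C)C(C)(C)C)ccc1C1=C2CC[C@@](C)(CC[C@@H](OS(C)(=O)=O)C(C)(C)OC(C)=O)O1 | intermediate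
22 | CNP0299249.1; (3'S,6'S) | CC(C)=CCc1cc2c(cc1O)Oc1cc(O)ccc1C1=C2CC[C@@](C)(CC[C@@H]2OC2(C)C)O1 | target

**Summary**
Total step count: 14. Longest linear sequence: 11 steps (steps 1–6 and 10–14); steps 7–9 make the C6 fragment.

Steps most likely to fail:

1. Step 10 (Proposed new method). Possible failures are elimination of HBr from 14 during the alkylation stage, slow O-attack on the allyl complex with competing β-hydride elimination to a diene, and low or reversed facial selectivity. Fallback (known chemistry; sets out from 9, returns at 16):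
   - (E)-3-methylpent-2-en-4-yn-1-ol F1 is semihydrogenated (Pd/CaCO3 poisoned with Pb(OAc)2, quinoline, H2) to (E)-3-methylpenta-2,4-dien-1-ol F2.
   - Sharpless asymmetric epoxidation (Ti(OiPr)4, D-(−)-diethyl tartrate, t-BuOOH) should give [(2R,3R)-3-ethenyl-3-methyloxiran-2-yl]methanol F3.
   - Hydride opening at C2 with NaAlH2(OCH2CH2OMe)2 gives (S)-3-methylpent-4-ene-1,3-diol F4.
   - I2/PPh3/imidazole gives (S)-5-iodo-3-methylpent-1-en-3-ol F5, and Et3SiOTf/2,6-lutidine gives its triethylsilyl ether F6.
   - The potassium enolate of 9 is alkylated with F6 to the C11-alkylated ketone F7.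
   - PPTS in MeOH, then PPTS in toluene over molecular sieves at 80 °C (desilylation, hemiketal formation, dehydration) gives 16.
   - Here the ring oxygen is that of the tertiary alcohol and the stereocentre is carried in unchanged from the epoxidation.

2. Step 11. Possible failures are hydrozirconation that is not selective for the vinyl group, γ-elimination of the allylic ether from the alkylzirconocene, and sluggish acylation by the hindered acid chloride. Fallback (sets out from 16, returns at 19):
   - 9-BBN hydroborates the vinyl group to the B-alkyl-9-borabicyclononane F8.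
   - Acid chloride 17 is converted with EtSH/Et3N into S-ethyl 2-acetoxy-2-methylpropanethioate F9.
   - Liebeskind–Srogl coupling of F8 with F9 (Pd2(dba)3, tri(2-furyl)phosphine, cuprous thiophene-2-carboxylate CuO2CC4H3S, THF, 50 °C) gives 19.

3. Step 3. Possible failures are loss of selectivity between C–I and C–Br in the oxidative addition, intermolecular arylation, and aldol self-condensation of the methyl ketone. Fallback (sets out from 4, returns at 5): photostimulated SRN1 ring closure of the ketone enolate onto the aryl iodide (KOtBu, DMSO, hν), a radical-anion chain without a transition metal, in which the iodide fragments much faster than the bromide. It makes no new compound.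

**Further compounds**
F1 | step 10 | (E)-3-methylpent-2-en-4-yn-1-ol (bought) | C#C/C(C)=C/CO
F2 | step 10 | (E)-3-methylpenta-2,4-dien-1-ol | C=C/C(C)=C/CO
F3 | step 10 | [(2R,3R)-3-ethenyl-3-methyloxiran-2-yl]methanol | OC[C@H]1O[C@]1(C)C=C
F4 | step 10 | (S)-3-methylpent-4-ene-1,3-diol | OCC[C@](C)(O)C=C
F5 | step 10 | (S)-5-iodo-3-methylpent-1-en-3-ol | ICC[C@](C)(O)C=C
F6 | step 10 | triethyl{[(S)-5-iodo-3-methylpent-1-en-3-yl]oxy}silane | ICC[C@](C)(O[Si](CC)(CC)CC)C=C
F7 | step 10 | 3,7-bis(tert-butyldimethylsilyloxy)-11-[(S)-3-methyl-3-(triethylsilyloxy)pent-4-en-1-yl]-2-(3-methylbut-2-en-1-yl)dibenz[b,f]oxepin-10(11H)-one | O=C1C(CC[C@](C)(O[Si](CC)(CC)CC)C=C)c2cc(CC=C(C)C)c(O[Si](C)(C)C(C)(C)C)cc2Oc2cc(O[Si](C)(C)C(C)(C)C)ccc21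
F8 | step 11 | B-alkyl-9-borabicyclo[3.3.1]nonane from 16 (boron on C5'), (R) at C3' | CC(C)=CCc1cc2c(cc1O[Si](C)(C)C(C)(C)C)Oc1cc(O[Si](C)(C)C(C)(C)C)ccc1C1=C2CC[C@@](C)(CCB2C3CCCC2CCC3)O1
F9 | step 11 | S-ethyl 2-acetoxy-2-methylpropanethioate | CCSC(=O)C(C)(C)OC(C)=O
F0 | step 3 | none | none
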